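## Retrosynthetic overview

1. The target is read as a methyl ester seco-depsidone: two orsellinate-type polyketide arenes (ring A = 3-hydroxymethyl-orsellinate, ring B = catechol phthalide) joined by an oxidatively formed aryl ether.
2. Last disconnection: the acetonide that ties the 4-OH of ring A to its CH2OH (12 ⇒ 13).
3. Key disconnection: the C5(ring B)–O bond, made as in the presumed biosynthesis by oxidising the ring B catechol to its o-quinone and capturing it at C5 with the salicylate oxygen of ring A, not by Ullmann or SNAr coupling.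
4. Ring B lactone: closed as phthalides are closed in nature, carboxylate onto an ortho benzylic carbon at the alcohol oxidation level (hydroxymethylation/lactonisation of 2,3-dimethoxy-5-methylbenzoic acid, from 3,4-dimethoxytoluene by ortho-lithiation/CO2); ring A comes from methyl orsellinate by C3 formylation, reduction and ketalisation.
5. Ring order: both benzene rings are bought; the lactone is the only ring closed (step 4), then the rings are joined (step 6) and the temporary acetonide ring is opened (step 7).

Assumption: the target has no stereocentre and no configurationally stable axis, so it is achiral and no step has to set configuration. Phthalide numbering used below: C1 (C=O), C3 (CH2), C4 (CH3), C5 (O-aryl), C6 and C7 (OH).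

## Route

Step 1
Reactants: 1 methyl 2,4-dihydroxy-6-methylbenzoate (methyl orsellinate)
Product: 2 methyl 3-formyl-2,4-dihydroxy-6-methylbenzoate
Conditions: Cl2CHOMe (1.3 equiv), TiCl4 (2.5 equiv), CH2Cl2, −10 °C → rt, 3 h; 1 M HCl, 0 °C; crystallisation
Reagents that add atoms: dichloromethyl methyl ether, COC(Cl)Cl
Why: Rieche formylation, in which the TiCl4-bound phenoxides deliver the electrophile ortho to oxygen; C3 is ortho to both hydroxyls and less hindered than C5 (flanked by the ring methyl), so the 3-formyl compound should be the main product and the minor 5-isomer is crystallised away.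

Step 2
Reactants: 2 methyl 3-formyl-2,4-dihydroxy-6-methylbenzoate
Product: 4 methyl 5-hydroxy-2,2,7-trimethyl-4H-1,3-benzodioxine-6-carboxylate, via triol 3 (not isolated)
Conditions: NaBH4 (0.6 equiv), THF/MeOH 4:1, 0 °C, 20 min; pH 6 phosphate quench, extraction, crude 3 not purified; then Me2C(OMe)2 (5 equiv), PPTS (10 mol%), acetone, rt, 3 h
Reagents that add atoms: 2,2-dimethoxypropane, COC(C)(C)OC
Why: Borohydride reduction of the aldehyde (ester untouched at 0 °C) followed by acid-catalysed ketal exchange; under equilibrium control the benzodioxine built on the 4-OH forms because it keeps the 2-OH hydrogen-bonded to the ester carbonyl, leaving only the salicylate OH free for step 6.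

Step 3
Reactants: 5 3,4-dimethoxytoluene
Product: 7 2,3-dimethoxy-5-methylbenzoic acid, via aryllithium 6 (not isolated)
Conditions: n-BuLi (1.2 equiv), TMEDA (1.2 equiv), Et2O, 0 °C → rt, 3 h; CO2 (solid), −78 °C → rt; 2 M HCl
Reagents that add atoms: carbon dioxide, O=C=O
Why: Directed ortho-metalation, in which methoxy-directed lithiation takes the ortho position not flanked by the methyl group, and the aryllithium is carboxylated by CO2.

Step 4
Reactants: 7 2,3-dimethoxy-5-methylbenzoic acid
Product: 9 6,7-dimethoxy-4-methylisobenzofuran-1(3H)-one, via hydroxymethyl acid 8 (not isolated)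
Conditions: 37% aq. CH2O (3 equiv), conc. HCl/AcOH 1:1, 85 °C, 4 h
Reagents that add atoms: formaldehyde, C=O
Why: Blanc-type hydroxymethylation and lactonisation (the classical meconin synthesis applied to the 5-methyl homologue): the electrophile enters para to the 3-methoxy group at the only position ortho to the carboxyl, and the acid closes onto the new benzylic carbon, the chemical counterpart of the benzylic hydroxylation/lactonisation that makes phthalides in nature.

Step 5
Reactants: 9 6,7-dimethoxy-4-methylisobenzofuran-1(3H)-one
Product: 10 6,7-dihydroxy-4-methylisobenzofuran-1(3H)-one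
Conditions: BBr3 (3 equiv), CH2Cl2, −78 °C → rt, 6 h; ice-water
Reagents that add atoms: none
Why: BBr3 ether cleavage (Lewis acid–base adduct, then SN2 by bromide on the O-methyl groups) frees the catechol; the phthalide lactone survives, and any ring-opened bromomethyl acid re-closes on aqueous work-up.

Step 6
Reactants: 4 methyl 5-hydroxy-2,2,7-trimethyl-4H-1,3-benzodioxine-6-carboxylate; 10 6,7-dihydroxy-4-methylisobenzofuran-1(3H)-one
Product: 12 methyl 5-[(6,7-dihydroxy-4-methyl-1-oxo-1,3-dihydroisobenzofuran-5-yl)oxy]-2,2,7-trimethyl-4H-1,3-benzodioxine-6-carboxylate, via o-quinone 11 (not isolated)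
Conditions: 10 (1.5 equiv), Ag2O (3 equiv), Na2SO4, MeCN, −20 °C, 20 min, cold filtration under Ar; filtrate added over 1 h to 4 (1.0 equiv) and Cs2CO3 (1.05 equiv) in DMF, −45 → −10 °C; aq. Na2S2O4/NaH2PO4 work-up (surplus 11 returns to 10 and is recovered)
Reagents that add atoms: none
Why: Proposed new method: Ag2O takes catechol 10 to o-quinone 11, in which C5 is the only unsubstituted ring carbon and the terminus of the dienone O=C7–C7a=C3a–C4=C5 (also conjugated to the lactone carbonyl), so the cesium phenoxide of 4, whose 4-OH and CH2OH are locked in the acetonide and whose para carbon is flanked by two substituents, adds through oxygen in a 1,6-oxa-Michael addition and the C5–H adduct tautomerises irreversibly to the aromatic catechol 12, whereas attack at the substituted ring carbons or at the carbonyls can only revert; the closest known reaction type is the conjugate addition of phenoxide, thiolate and amine nucleophiles to quinones, which is the polar counterpart of the oxidative C–O phenol coupling presumed to join the two rings in nature.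

Step 7
Reactants: 12 methyl 5-[(6,7-dihydroxy-4-methyl-1-oxo-1,3-dihydroisobenzofuran-5-yl)oxy]-2,2,7-trimethyl-4H-1,3-benzodioxine-6-carboxylate
Product: 13 methyl 2-[(6,7-dihydroxy-4-methyl-1-oxo-1,3-dihydroisobenzofuran-5-yl)oxy]-4-hydroxy-3-(hydroxymethyl)-6-methylbenzoate
Conditions: AcOH/H2O/THF 3:1:1, 35 °C, 4 h, Ar
Reagents that add atoms: none
Why: Acid-catalysed hydrolysis of the phenolic ketal, which is far more labile than the methyl ester, lactone or diaryl ether; the water-rich medium returns any benzylic cation to the same alcohol, and no stereocentre is formed anywhere in the route.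

## Compound list

1 | methyl 2,4-dihydroxy-6-methylbenzoate (methyl orsellinate) | COC(=O)c1c(C)cc(O)cc1O | starting material
2 | methyl 3-formyl-2,4-dihydroxy-6-methylbenzoate | COC(=O)c1c(C)cc(O)c(C=O)c1O | intermediate
3 | methyl 2,4-dihydroxy-3-(hydroxymethyl)-6-methylbenzoate | COC(=O)c1c(C)cc(O)c(CO)c1O | intermediate
4 | methyl 5-hydroxy-2,2,7-trimethyl-4H-1,3-benzodioxine-6-carboxylate | COC(=O)c1c(C)cc2OC(C)(C)OCc2c1O | intermediate
5 | 3,4-dimethoxytoluene (1,2-dimethoxy-4-methylbenzene) | Cc1ccc(OC)c(OC)c1 | starting material
6 | (2,3-dimethoxy-5-methylphenyl)lithium | [Li]c1cc(C)cc(OC)c1OC | intermediate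
7 | 2,3-dimethoxy-5-methylbenzoic acid | Cc1cc(OC)c(OC)c(C(=O)O)c1 | intermediate
8 | 6-(hydroxymethyl)-2,3-dimethoxy-5-methylbenzoic acid | Cc1cc(OC)c(OC)c(C(=O)O)c1CO | intermediate
9 | 6,7-dimethoxy-4-methylisobenzofuran-1(3H)-one | Cc1cc(OC)c(OC)c2C(=O)OCc12 | intermediate
10 | 6,7-dihydroxy-4-methylisobenzofuran-1(3H)-one | Cc1cc(O)c(O)c2C(=O)OCc12 | intermediate
11 | 4-methylisobenzofuran-1,6,7(3H)-trione | CC1=CC(=O)C(=O)C2=C1COC2=O | intermediate
12 | methyl 5-[(6,7-dihydroxy-4-methyl-1-oxo-1,3-dihydroisobenzofuran-5-yl)oxy]-2,2,7-trimethyl-4H-1,3-benzodioxine-6-carboxylate | COC(=O)c1c(C)cc2OC(C)(C)OCc2c1Oc1c(C)c2COC(=O)c2c(O)c1O | intermediate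
13 | methyl 2-[(6,7-dihydroxy-4-methyl-1-oxo-1,3-dihydroisobenzofuran-5-yl)oxy]-4-hydroxy-3-(hydroxymethyl)-6-methylbenzoate | COC(=O)c1c(C)cc(O)c(CO)c1Oc1c(C)c2c(c(O)c1O)C(=O)OC2 | target

## Step count and risks

Total step count: 7 (steps 1–2 build the ring A partner, steps 3–5 the ring B partner, steps 6–7 follow convergence).
Longest linear sequence: 5 steps (5 → 7 → 9 → 10 → 12 → 13).

Steps most likely to fail:

**Step 6 (highest risk).** The ambident phenoxide may attack through carbon, the base may tautomerise 11 to a quinone methide (which would give a benzyl aryl ether), and adduct and quinone may exchange redox state. The fallback sets out from 9 and comes back at 12. Compound 9 is brominated at C5, its only free ring position (Br2, NaOAc, AcOH), to 5-bromo-6,7-dimethoxy-4-methylisobenzofuran-1(3H)-one F1. BBr3 then gives 5-bromo-6,7-dihydroxy-4-methylisobenzofuran-1(3H)-one F2, and Ag2O gives 5-bromo-4-methylisobenzofuran-1,6,7(3H)-trione F3. On F3 the cesium phenoxide of 4 replaces bromide by addition–elimination, the established substitution chemistry of haloquinones, so no C–H tautomerisation and no redox exchange is needed. This gives the aryloxy-o-quinone methyl 2,2,7-trimethyl-5-[(4-methyl-1,6,7-trioxo-1,3,6,7-tetrahydroisobenzofuran-5-yl)oxy]-4H-1,3-benzodioxine-6-carboxylate F4, which aq. Na2S2O4 reduces to 12.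

**Step 1.** Formylation may favour C5 or give an inseparable mixture. The fallback sets out from 1 and comes back at 2. Compound 1 is O-allylated at the non-chelated 4-OH (allyl bromide, K2CO3, acetone) to methyl 4-(allyloxy)-2-hydroxy-6-methylbenzoate F5. Aromatic Claisen rearrangement (PhNEt2, 190 °C) moves the allyl group to C3, the ortho carbon favoured by bond fixation in the chelated salicylate and the one not flanked by the ring methyl, giving methyl 3-allyl-2,4-dihydroxy-6-methylbenzoate F6. Isomerisation catalysed by PdCl2(MeCN)2 gives methyl 2,4-dihydroxy-6-methyl-3-[(E)-prop-1-en-1-yl]benzoate F7, and Lemieux–Johnson cleavage (OsO4 cat., NaIO4, THF/H2O) gives 2.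

**Step 4.** The electrophile may enter at the other free ring position, or diarylmethanes may form. The fallback sets out from 7 and comes back at 9. Carboxylate-directed ortho C–H palladation by divalent palladium (Pd(OAc)2 10 mol%, K2HPO4, CH2Br2 as solvent, 140 °C) alkylates the only ortho C–H to give 6-(bromomethyl)-2,3-dimethoxy-5-methylbenzoic acid F8 as its potassium salt, which lactonises in the flask by SN2 to 9.

## Further compounds

F1 | step 6 | 5-bromo-6,7-dimethoxy-4-methylisobenzofuran-1(3H)-one | Cc1c(Br)c(OC)c(OC)c2C(=O)OCc12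
F2 | step 6 | 5-bromo-6,7-dihydroxy-4-methylisobenzofuran-1(3H)-one | Cc1c(Br)c(O)c(O)c2C(=O)OCc12
F3 | step 6 | 5-bromo-4-methylisobenzofuran-1,6,7(3H)-trione | CC1=C(Br)C(=O)C(=O)C2=C1COC2=O
F4 | step 6 | methyl 2,2,7-trimethyl-5-[(4-methyl-1,6,7-trioxo-1,3,6,7-tetrahydroisobenzofuran-5-yl)oxy]-4H-1,3-benzodioxine-6-carboxylate | COC(=O)c1c(C)cc2OC(C)(C)OCc2c1OC1=C(C)C2=C(C(=O)OC2)C(=O)C1=O
F5 | step 1 | methyl 4-(allyloxy)-2-hydroxy-6-methylbenzoate | COC(=O)c1c(C)cc(OCC=C)cc1O
F6 | step 1 | methyl 3-allyl-2,4-dihydroxy-6-methylbenzoate | COC(=O)c1c(C)cc(O)c(CC=C)c1O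
F7 | step 1 | methyl 2,4-dihydroxy-6-methyl-3-[(E)-prop-1-en-1-yl]benzoate | COC(=O)c1c(C)cc(O)c(/C=C/C)c1O
F8 | step 4 | 6-(bromomethyl)-2,3-dimethoxy-5-methylbenzoic acid | Cc1cc(OC)c(OC)c(C(=O)O)c1CBr
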